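The 20-membered macrolactam is cut at the E-alkene on C9b, the quaternary carbon shared by the dihydrofuran ring and the cyclohexanone ring of the hexahydrodibenzofuran. Because C9b is fully substituted, a formyl group placed there lacks an α-hydrogen and keeps its configuration however long a dilute ring closure takes. One intramolecular Horner–Wadsworth–Emmons reaction then makes the C=C bond, sets its E geometry and closes the macrocycle. The precursor is the C9b aldehyde whose C8 carries the E-cinnamamide of N4-Boc-spermidine, the butyl-end nitrogen bearing a diethyl phosphonoacetyl group. The C3 ketone is masked as a C2-symmetric (R,R)-hydrobenzoin ketal, which also resolves the racemic Diels–Alder core without added steps.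

Key step: step 11

Assumption: the ketal diastereomer with the (4aR,9bS) core is identified by single-crystal X-ray diffraction (diol carbons as internal reference, bromine as anomalous scatterer) before it is carried on, since elution order cannot be predicted.

Step 1
Reactants: 1 5-bromosalicylaldehyde; 2 ethyl diazoacetate
Product: 4 ethyl 5-bromobenzofuran-3-carboxylate, via 2-hydroxy-2,3-dihydrobenzofuran hemiacetal 3 (not isolated)
Conditions: HBF4·OEt2 (10 mol %), CH2Cl2, rt, slow addition of 2; then conc. H2SO4, rt
Reagents that add atoms: none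
Why: Acid-catalysed addition of the diazoester to the aldehyde with loss of N2 and a 1,2-aryl shift (Roskamp-type homologation) gives the α-formyl arylacetate, which the phenol traps as hemiacetal 3 and H2SO4 dehydrates to the aromatic benzofuran; no stereocentre is involved.

Step 2
Reactants: 4 ethyl 5-bromobenzofuran-3-carboxylate; 5 (E)-1-methoxy-3-(trimethylsilyloxy)buta-1,3-diene
Product: 7 ethyl rac-(4aR,9bS)-8-bromo-3-oxo-4,4a-dihydrodibenzo[b,d]furan-9b(3H)-carboxylate, via silyl enol ether cycloadduct 6 (not isolated)
Conditions: 5 (4 equiv), CH2Cl2, 1.6 GPa, 25–40 °C; then 1 M HCl, THF, 0 °C to rt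
Reagents that add atoms: none
Why: This is a normal-electron-demand dearomative Diels–Alder reaction of a 3-acylbenzofuran under hyperbaric activation, in which the CH2 terminus of 5 bonds to benzofuran C2 (β to the ester) and the methoxy-bearing terminus to C3, suprafacial addition forces the cis C4a–H/C9b–ester fusion (racemic), and acid then unmasks the C3 ketone and eliminates methanol.

Step 3
Reactants: 7 racemic enone ester
Product: 8 ethyl rac-(4aR,9bS)-8-bromo-3-oxo-2,3,4,4a-tetrahydrodibenzo[b,d]furan-9b(1H)-carboxylate
Conditions: H2 (1 atm), RhCl(PPh3)3 (5 mol %), benzene–EtOH 1:1, rt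
Reagents that add atoms: none
Why: Homogeneous hydrogenation with RhCl(PPh3)3 saturates a disubstituted enone C=C next to a quaternary carbon (as in the 1,2-selective reduction of steroidal 1,4-dien-3-ones) without touching aryl bromide, ester or ketone, and it removes the one pathway (retro-oxa-Michael to a symmetric dienone) by which C9b could later racemise.

Step 4
Reactants: 8 racemic keto ester
Product: 9 ethyl (4aR,9bS,4'R,5'R)-8-bromo-4',5'-diphenyl-1,2,4,4a-tetrahydro-9bH-spiro[dibenzo[b,d]furan-3,2'-[1,3]dioxolane]-9b-carboxylate
Conditions: (R,R)-hydrobenzoin (1.1 equiv), p-TsOH·H2O (5 mol %), benzene, reflux, azeotropic water removal; diastereomers separated by chromatography, then crystallisation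
Reagents that add atoms: (1R,2R)-1,2-diphenylethane-1,2-diol, O[C@H](c1ccccc1)[C@H](O)c1ccccc1
Why: Acid-catalysed ketalisation with a C2-symmetric enantiopure diol creates no stereocentre at C3, so each enantiomer of 8 gives exactly one diastereomer, and their separation (resolution through covalent diastereomers) fixes the absolute configuration of C4a and C9b.

Step 5
Reactants: 9 ketal ester
Product: 10 [(4aR,9bR,4'R,5'R)-8-bromo-4',5'-diphenyl-1,2,4,4a-tetrahydro-9bH-spiro[dibenzo[b,d]furan-3,2'-[1,3]dioxolan]-9b-yl]methanol
Conditions: LiAlH4, THF, 0 °C; aqueous NaOH work-up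
Reagents that add atoms: none
Why: Hydride reduction of the ester gives the neopentyl alcohol while ketal and aryl bromide are inert at 0 °C and both stereocentres stay untouched (the C9b descriptor changes only through substituent priorities).

Step 6
Reactants: 11 N1,N4-bis-Boc-spermidine (butyl-end NH2 free); 12 diethylphosphonoacetic acid
Product: 13 tert-butyl N-[3-(tert-butoxycarbonylamino)propyl]-N-[4-(2-diethoxyphosphorylacetamido)butyl]carbamate
Conditions: EDC·HCl, HOBt, CH2Cl2, 0 °C to rt
Reagents that add atoms: none
Why: Carbodiimide amide coupling can occur only at the single free amine, so the phosphonoacetyl group is placed unambiguously on the butyl-end nitrogen N8.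

Step 7
Reactants: 13 bis-Boc phosphonoacetamide
Product: 14 N8-(diethoxyphosphorylacetyl)spermidine dihydrochloride
Conditions: 4 M HCl in dioxane, CH2Cl2, 0 °C to rt
Reagents that add atoms: hydrogen chloride, Cl
Why: Boc acidolysis frees N1 and N4 together, and the amide and the ethyl phosphonate esters are stable to anhydrous HCl at room temperature.

Step 8
Reactants: 14 N8-(diethoxyphosphorylacetyl)spermidine dihydrochloride; 15 N-acryloxysuccinimide
Product: 17 N1-acryloyl-N4-Boc-N8-(diethoxyphosphorylacetyl)spermidine, via N4-unprotected acrylamide 16 (not isolated)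
Conditions: Et3N (3.5 equiv), 15 (0.95 equiv, slow addition), CH2Cl2–DMF, −20 °C; then Boc2O (1.2 equiv), rt
Reagents that add atoms: di-tert-butyl dicarbonate, CC(C)(C)OC(=O)OC(=O)OC(C)(C)C
Why: N-Hydroxysuccinimide esters acylate the unhindered primary amine of a polyamine much faster than the internal secondary amine (the basis of terminal-selective spermidine acylation), so 16 should form first and its remaining N4–H is then capped in the same flask by standard Boc protection.

Step 9
Reactants: 10 bromo ketal alcohol; 17 acrylamide chain
Product: 18 C8 E-cinnamamide alcohol: 10 with Br replaced by (E)-CH=CH–C(O)NH(CH2)3N(Boc)(CH2)4NHC(O)CH2P(O)(OEt)2; (4aR,9bR,4'R,5'R)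
Conditions: Pd(OAc)2 (5 mol %), P(o-tol)3 (15 mol %), Et3N (3 equiv), DMF, 100 °C
Reagents that add atoms: none
Why: In this Mizoroki–Heck reaction zerovalent palladium inserts into the C8–Br bond, syn-insertion at the acrylamide CH2 and syn-β-hydride elimination give the E-cinnamamide, and alcohol, ketal, Boc group and phosphonate are inert to Et3N at this temperature.

Step 10
Reactants: 18 cinnamamide alcohol
Product: 19 C9b aldehyde: 18 with CH2OH oxidised to CHO; (4aR,9bS,4'R,5'R)
Conditions: Dess–Martin periodinane (1.3 equiv), CH2Cl2, 0 °C to rt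
Reagents that add atoms: none
Why: Dess–Martin oxidation turns the neopentyl primary alcohol into the aldehyde under neutral, non-aqueous conditions that neither over-oxidise it, deprotonate the phosphonoacetamide nor hydrolyse the ketal.

Step 11
Reactants: 19 aldehyde phosphonoacetamide
Product: 20 N4-Boc (R,R)-hydrobenzoin ketal of the target macrocycle; (4aR,9bS), both enoyl C=C bonds E
Conditions: LiCl (20 equiv), DBU (5 equiv), MeCN, 19 added by syringe pump over 12 h to a final 1 mM, rt to 40 °C
Reagents that add atoms: none
Why: Li+ chelates the phosphoryl and amide carbonyl oxygens of the phosphonoacetamide and so acidifies its P–CH2–C(O) hydrogens enough for DBU; the carbanion adds reversibly to the C9b formyl carbon and the oxaphosphetane collapses, with loss of lithium diethyl phosphate, to the α,β-unsaturated amide. This is the Masamune–Roush variant of the Horner–Wadsworth–Emmons olefination run intramolecularly, a reaction type well established for closing macrocyclic enoates and enoyl amides. The 20-membered ring closes end to end, the carbanion carbon at the butyl terminus of the chain bonding to the exocyclic formyl carbon, and syringe-pump addition keeps open-chain 19 so dilute that cyclisation should outrun dimerisation. No stereocentre is formed and none is at risk, since C9b bears no hydrogen, the aldehyde has no α-hydrogen, and C4a is tied to C9b by the cis ring fusion. E geometry follows from reversible addition of the stabilised phosphonate and from the bulk of quaternary C9b, which disfavours the oxaphosphetane leading to the Z-alkene. The selectivity needed is reaction at the aldehyde alone, secured by the ketal on C3, the carbamate on N4 and the low electrophilicity of the cinnamamide towards a lithium-chelated carbanion.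

Step 12
Reactants: 20 protected macrocycle
Product: 21 target macrolactam, (4aR,9bS), free base
Conditions: TFA–H2O 9:1, 0 °C to rt; then aq. K2CO3, extraction
Reagents that add atoms: water, O
Why: Aqueous acid performs ketal hydrolysis and Boc acidolysis in one operation, the two enoyl amides are acid-stable, and any reversible retro-oxa-Michael opening of the β-aryloxy ketone can only re-close to the same cis-fused C4a because C9b is fixed.

Compound list
1 | 5-bromosalicylaldehyde | O=Cc1cc(Br)ccc1O | starting material
2 | ethyl diazoacetate | CCOC(=O)C=[N+]=[N-] | starting material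
3 | ethyl 5-bromo-2-hydroxy-2,3-dihydrobenzofuran-3-carboxylate (hemiacetal, mixture of stereoisomers) | CCOC(=O)C1C(O)Oc2ccc(Br)cc12 | intermediate
4 | ethyl 5-bromobenzofuran-3-carboxylate | CCOC(=O)c1coc2ccc(Br)cc12 | intermediate
5 | (E)-1-methoxy-3-(trimethylsilyloxy)buta-1,3-diene | CO/C=C/C(=C)O[Si](C)(C)C | starting material
6 | ethyl 8-bromo-1-methoxy-3-(trimethylsilyloxy)-1,4,4a,9b-tetrahydrodibenzofuran-9b-carboxylate (racemic, cis-fused, C1 epimers) | C[Si](C)(C)OC1=CC(OC)[C@]2(C(=O)OCC)c3cc(Br)ccc3O[C@@H]2C1 | intermediate
7 | ethyl rac-(4aR,9bS)-8-bromo-3-oxo-4,4a-dihydrodibenzo[b,d]furan-9b(3H)-carboxylate (racemic, relative configuration drawn) | O=C1C=C[C@]2(C(=O)OCC)c3cc(Br)ccc3O[C@@H]2C1 | intermediate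
8 | ethyl rac-(4aR,9bS)-8-bromo-3-oxo-2,3,4,4a-tetrahydrodibenzo[b,d]furan-9b(1H)-carboxylate (racemic, relative configuration drawn) | O=C1CC[C@]2(C(=O)OCC)c3cc(Br)ccc3O[C@@H]2C1 | intermediate
9 | ethyl (4aR,9bS,4'R,5'R)-8-bromo-4',5'-diphenyl-1,2,4,4a-tetrahydro-9bH-spiro[dibenzo[b,d]furan-3,2'-[1,3]dioxolane]-9b-carboxylate | O1[C@H](c5ccccc5)[C@@H](c5ccccc5)OC12CC[C@]3(C(=O)OCC)c4cc(Br)ccc4O[C@@H]3C2 | intermediate
10 | [(4aR,9bR,4'R,5'R)-8-bromo-4',5'-diphenyl-1,2,4,4a-tetrahydro-9bH-spiro[dibenzo[b,d]furan-3,2'-[1,3]dioxolan]-9b-yl]methanol | O1[C@H](c5ccccc5)[C@@H](c5ccccc5)OC12CC[C@]3(CO)c4cc(Br)ccc4O[C@@H]3C2 | intermediate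
11 | N1,N4-bis-Boc-spermidine, tert-butyl N-(4-aminobutyl)-N-[3-(tert-butoxycarbonylamino)propyl]carbamate (catalogue polyamine building block) | NCCCCN(CCCNC(=O)OC(C)(C)C)C(=O)OC(C)(C)C | starting material
12 | diethylphosphonoacetic acid | CCOP(=O)(CC(=O)O)OCC | starting material
13 | tert-butyl N-[3-(tert-butoxycarbonylamino)propyl]-N-[4-(2-diethoxyphosphorylacetamido)butyl]carbamate | CCOP(=O)(OCC)CC(=O)NCCCCN(C(=O)OC(C)(C)C)CCCNC(=O)OC(C)(C)C | intermediate
14 | N8-(diethoxyphosphorylacetyl)spermidine dihydrochloride | CCOP(=O)(OCC)CC(=O)NCCCCNCCCN.Cl.Cl | intermediate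
15 | N-acryloxysuccinimide | C=CC(=O)ON1C(=O)CCC1=O | starting material
16 | N1-acryloyl-N8-(diethoxyphosphorylacetyl)spermidine | CCOP(=O)(OCC)CC(=O)NCCCCNCCCNC(=O)C=C | intermediate
17 | N1-acryloyl-N4-Boc-N8-(diethoxyphosphorylacetyl)spermidine | CCOP(=O)(OCC)CC(=O)NCCCCN(C(=O)OC(C)(C)C)CCCNC(=O)C=C | intermediate
18 | (4aR,9bR,4'R,5'R) ketal alcohol bearing at C8 the E-cinnamamide chain that ends in the diethyl phosphonoacetamide | O1[C@H](c5ccccc5)[C@@H](c5ccccc5)OC12CC[C@]3(CO)c4cc(/C=C/C(=O)NCCCN(C(=O)OC(C)(C)C)CCCCNC(=O)CP(=O)(OCC)OCC)ccc4O[C@@H]3C2 | intermediate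
19 | (4aR,9bS,4'R,5'R) ketal C9b-carbaldehyde bearing the same chain (precursor of the key step) | O1[C@H](c5ccccc5)[C@@H](c5ccccc5)OC12CC[C@]3(C=O)c4cc(/C=C/C(=O)NCCCN(C(=O)OC(C)(C)C)CCCCNC(=O)CP(=O)(OCC)OCC)ccc4O[C@@H]3C2 | intermediate
20 | N4-Boc (R,R)-hydrobenzoin ketal of the target macrocycle, (4aR,9bS), E,E | O1[C@H](c6ccccc6)[C@@H](c6ccccc6)OC12CC[C@]34/C=C/C(=O)NCCCCN(C(=O)OC(C)(C)C)CCCNC(=O)/C=C/c5ccc(c3c5)O[C@@H]4C2 | intermediate
21 | target macrolactam CNP0415009.1, (4aR,9bS), E,E | O=C1CC[C@]23/C=C/C(=O)NCCCCNCCCNC(=O)/C=C/c4ccc(c2c4)O[C@@H]3C1 | target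

Total step count: 12. Longest linear sequence: 9 (steps 1–5 and 9–12). The chain (steps 6–8) is made in parallel.

Steps most likely to fail

Step 11. Addition to the neopentyl formyl group may be so slow that intermolecular olefination to dimers and oligomers overtakes ring closure, or the chain may not reach a productive conformation.
- The fallback reverses the order of the two C–C couplings and sets out from 10 and 17.
- Alcohol 10 is oxidised with Dess–Martin periodinane to the 8-bromo C9b-carbaldehyde F1.
- An intermolecular LiCl/DBU olefination of it with phosphonate 17 at normal concentration gives the open-chain bromo bis-enoyl amide F2.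
- An intramolecular Mizoroki–Heck reaction (Pd(OAc)2, P(o-tol)3, Et3N, DMF, high dilution) between C8–Br and the terminal acrylamide then closes the same 20-membered ring. This comes back to the route at 20.

Step 2. The push–pull C2=C3 bond of the benzofuran may be too poor a dienophile, so that decomposition of the diene outruns cycloaddition, or the adduct may revert to the aromatic starting material.
- The fallback is a Robinson-type annulation that sets out from hemiacetal 3, isolated by leaving out the H2SO4 treatment of step 1.
- As the ring tautomer of an α-formyl arylacetate, 3 undergoes Et3N-catalysed Michael addition to methyl vinyl ketone at C3. This gives the quaternary lactol ethyl 5-bromo-2-hydroxy-3-(3-oxobutyl)-2,3-dihydrobenzofuran-3-carboxylate F3.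
- Heating with p-TsOH in toluene lets the terminal ketone enol attack the lactol carbon (or aldol condensation is followed by oxa-Michael addition of the phenol). This closes the cyclohexanone ring cis-fused.
- The fallback comes back to the route at 8 and needs neither high pressure nor step 3.

Step 4. The two ketal diastereomers may co-elute and co-crystallise, both as esters and after step 5 as alcohols, which would leave the resolution incomplete.
- The fallback sets out from 8 and separates the enantiomers directly by preparative supercritical-fluid chromatography on an amylose tris(3,5-dimethylphenylcarbamate) stationary phase.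
- This gives the enantiopure keto ester ethyl (4aR,9bS)-8-bromo-3-oxo-2,3,4,4a-tetrahydrodibenzo[b,d]furan-9b(1H)-carboxylate F4.
- Ketalisation under the step 4 conditions then gives one diastereomer only and comes back to the route at 9.

Further compounds
F1 | step 11 | (4aR,9bS,4'R,5'R)-8-bromo-4',5'-diphenyl-1,2,4,4a-tetrahydro-9bH-spiro[dibenzo[b,d]furan-3,2'-[1,3]dioxolane]-9b-carbaldehyde | O1[C@H](c5ccccc5)[C@@H](c5ccccc5)OC12CC[C@]3(C=O)c4cc(Br)ccc4O[C@@H]3C2
F2 | step 11 | open-chain 8-bromo ketal with the C9b E-enoyl amide chain ending in the N1-acrylamide, (4aR,9bS,4'R,5'R) | O1[C@H](c5ccccc5)[C@@H](c5ccccc5)OC12CC[C@]3(/C=C/C(=O)NCCCCN(C(=O)OC(C)(C)C)CCCNC(=O)C=C)c4cc(Br)ccc4O[C@@H]3C2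
F3 | step 2 | ethyl 5-bromo-2-hydroxy-3-(3-oxobutyl)-2,3-dihydrobenzofuran-3-carboxylate (racemic, lactol epimers) | CCOC(=O)C1(CCC(C)=O)C(O)Oc2ccc(Br)cc12
F4 | step 4 | ethyl (4aR,9bS)-8-bromo-3-oxo-2,3,4,4a-tetrahydrodibenzo[b,d]furan-9b(1H)-carboxylate | O=C1CC[C@]2(C(=O)OCC)c3cc(Br)ccc3O[C@@H]2C1
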